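The solution cannot hold the J this flask needs: 0.10 M of Z stands against 5.4 mM of J, so, taking one J per X, count 18.5 refills of the solution.

| flask | Z | J | remark | time |
|---|---|---|---|---|
| epsilon | 0.067 M | 5.4 mM (held) | run made earlier |  |
| gamma | 0.15 M | 5.4 mM (held) | run made earlier |  |
| flask | 0.10 M | 5.4 mM (held) |  | 10 h |

| run | time / h | X / % | Z / % |
|---|---|---|---|
| epsilon | 1.00 | 43.6 | 55.7 |
| epsilon | 1.33 | 55.6 | 42.4 |
| epsilon | 2.00 | 76.3 | 22.2 |
| epsilon | 3.00 | 88.8 | 8.7 |
| epsilon | 5.00 | 95.3 | 4.6 |
| epsilon | 8.00 | 94.6 | 4.1 |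
| epsilon | 12.0 | 96.0 | 4.6 |
| gamma | 1.50 | 37.6 | 60.9 |
| gamma | 3.00 | 70.8 | 29.7 |
| gamma | 5.00 | 91.4 | 9.6 |
| gamma | 6.00 | 93.2 | 4.8 |
| gamma | 8.00 | 95.9 | 6.5 |
| gamma | 10.0 | 95.7 | 2.5 |
| gamma | 12.0 | 95.4 | 5.4 |

(standard deviation of a reading: 1 percentage point)

* amount of X in percent of the Z charged, at 30 min, 2.5 h and 10 h

- at the start none of J is in solution

Start from the bench rule for a gas reaction: uptake runs steadily, so X grows on a straight line. Read the line from the gamma run, 70.8% of 0.15 M by 3.00 h. This gives the refill time, the time in which X equal to the saturation concentration of J appears: 9.15 min. In the flask, 30 min is 3.28 refills, so I reckon X at 17.7%.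

The line breaks where it asks for more than the charge: at 5.00 h it puts the gamma run at 118%, against 91.4% read. At 1.50 h it puts the gamma run at 35.4%, against 37.6% read; at 3.00 h, the reading it was drawn through, [Z] stands at 44.5 mM. Below that level, treat a smaller charge as the gamma run entered later, by the refills it lacks. Between the two gamma readings, let [Z] fall exponentially, at 0.565 h⁻¹.

Test this on the epsilon run. It enters 2.34 h late, so at 1.00 h it should show [Z] 36.7 mM, and 37.3 mM is read. The flask enters 1.41 h late, which gives [Z] 26.6 mM at 2.5 h, so, counting the Z gone as X, I reckon X at 73.4%. For 10 h, take the plateau, 95.7% in gamma at that time.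

The forecast gives 13%, 76% and 95.5%, holding that “the reaction is reversible and stops there”. Its first value is lower than mine and its second higher.

The flask gives 17.7%, 75.4% and 95.3%.

    J ⇌ G, rate k1*(csat - [G]) (kL = 0.150 min⁻¹)
    Z + G ⇌ X (K = 4100 L mol⁻¹, k = 6.10 L mol⁻¹ min⁻¹)
    G → L (k = 0.0120 min⁻¹)

In the flask, G has a half-life of 1.1 min by the forward path to X alone, with the other concentrations as charged, shorter than the 4.62 min in which the passage of J closes half the gap to saturation. Against the refill time of 9.15 min, the flask at 1.00 h holds [G] at 1.53 mM, and at that level the passage of J brings in an amount equal to the saturation concentration in 9.29 min.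

The runs were computed with constants of no real substance, and the scatter is random.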